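The readings come from a simulation with constants of no real substance; noise was put on by code.

D comes late in the dusk flask, and its amount at the asked time is the hard number.

| setting | dusk | winter | flask |
|---|---|---|---|
| X | 20 mM | 30 mM | 20 mM |
| G | 21 mM (fed, over 4.0 h) | 21 mM (fed, over 4.0 h) | 21.0 mM (fed, over 4.0 h) |
| remark | the very flask that is asked about, followed so far; the fed solution adds 0.10 times the starting volume | run made earlier; the fed solution adds 0.10 times the starting volume | the fed solution adds 0.10 times the starting volume |
| time |  |  | 12 h |

- dusk (time / h: X / %, D / %): 1.00: 88.0, 0.7; 2.00: 69.2, 0.2; 3.00: 50.6, 0.1; 4.00: 35.5, 0.9; 5.00: 26.7, 1.9; 6.00: 21.3, 2.9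
- winter (time / h: X / %, D / %): 0.833: 91.8, 0.4; 1.50: 83.1, 0; 2.50: 67.4, 0; 3.00: 61.7, 0.3; 4.00: 47.8, 1.0; 5.00: 43.0, 2.7

(readings scatter by 0.5 percentage points)

- charges are per starting volume, the dose included; the dosed solution carries all of it
- the numbers in the tables scatter by 0.5 percentage points (one standard deviation)
- a reading or a percentage of D counts all its forms, free or not
- the reaction counts as stopped when no species that holds the X changes by six tenths of a point or more over the second half of the time

- at 12 h, what has stopped the reaction, if anything has (it is still moving / all of X has reacted / forward and back rates have come level)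
- part of the X gone at 12 h
- the D standing at 12 h, as a percentage of the X charged
- the E standing at 12 h, as a percentage of the X charged

In the dusk flask, D reads 0.1% at 3.00 h, inside the scatter of 0.5 percentage points, then 0.9% at 4.00 h and 2.9% at 6.00 h. Such a lag (an induction period) suggests unseen species between X and D.

My own reckoning assumes a steady pool behind D and two slow first-order steps from that pool to D. D then grows with the square of the time, so its square root climbs on a straight line. This gives the root rate, the hourly rise of the square root of the D fraction. The dusk readings at 4.00 h and 6.00 h put it at 0.0377 /h. Traced back, the root reaches zero at 1.48 h, so the clock of D starts there. Carried forward to 12 h, it gives D of 15.7%.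

The weak link is the pair of readings, since each carries the scatter. The pair at 5.00 h and 6.00 h gives a root rate of 0.0325 /h, and so D of 13.3%. My reckoning therefore commits to D between these two values.

The forecast says it is still moving, with X gone 85% (81% to 91%), D 9.5% (6% to 17%) and E 75.5% (67% to 81%). In its words, D “grows roughly linearly”, and its D is what a straight line through the last two dusk readings gives. My D stands higher than the forecast's.

The flask gives: it is still moving, with X gone 83.7%, D 15.5% and E 25.7%.

    X + G → E (k = 1.20 /M/min)
    G + E → Q (k = 0.380 /M/min)
    E → J (k = 0.00160 /min)
    J → D (k = 0.00170 /min)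
    L ⇌ D, rate k5*(cs5 - [D]) while solid is left; crystals form when [D] > cs5 (solubility = 0.320 mM, k = 0.110 /min)
    G → Z (k = 4.60 × 10⁻⁶ /min)

E stands below the forecast's 75.5%, and Q holds 20.2% and J 22.2% at 12.0 h. From 3.52% D at 6.00 h to 15.5% at 12 h, the root of the D fraction in the flask climbed at 0.0343 /h, beside the root rate of 0.0377 /h read off the dusk readings. Read at 8.0 h, the same flask is reckoned from the root rate at 6.04% D. That neighbour holds 6.97% D.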